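The numbers in the tables are simulated on assumed constants, noise included.

- Temperature and time reach a flask here through one figure, the burn: I work with the fraction of starting material left and take −ln of it. In a pseudo-first-order reading, with c(free catalyst) held, the burn is a rate constant times time, and stages add.

| flask | starting material | free catalyst | temperature | remark | time |
|---|---|---|---|---|---|
| east | 3 M | 9.4 mM | 2 °C | run made earlier |  |
| south-west | 3 M | 21 mM | 19 °C | run made earlier |  |
| Thursday's | 3.0 M | 14 mM |  | at 25 °C until 80 s, from then on at −5 °C | 4.0 min |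
| Tuesday's | 3.0 M | 14 mM | −5 °C |  | 4.0 min |
| Sunday's | 3.0 M | 14 mM | 10 °C |  | 4.0 min |
| Saturday's | 3.0 M | 14 mM | 25 °C |  | 4.0 min |

- east (time / min: product / %, starting material / %): 0.250: 0.6, 98.6; 0.500: 0.9, 98.2; 0.833: 2.1, 97.0; 1.50: 4.7, 94.0; 3.00: 8.9, 90.9
- south-west (time / s: product / %, starting material / %): 10.0: 4.0, 96.5; 15.0: 4.0, 95.1; 30.0: 10.3, 89.8; 60.0: 20.0, 79.6

(scatter of a reading: 0.5 percentage points)

* the best flask by amount of product, in percent of the starting material charged; "all alike" if 1.5 percentage points covers them all (Thursday's / Tuesday's / Sunday's / Saturday's / all alike)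
* amount of product at the end, in percent of the starting material charged, Thursday's
* amount of product at the end, in percent of the starting material charged, Tuesday's
* amount of product at the end, in percent of the starting material charged, Sunday's
* amount of product at the end, in percent of the starting material charged, Saturday's

- The east run keeps 90.9% after 3.00 min, a burn of 0.0954, and the south-west run keeps 79.6% after 60.0 s.
- Scaled in proportion to c(free catalyst) = 14 mM, these readings give 0.0474 min⁻¹ at 2 °C and 0.152 min⁻¹ at 19 °C, so I read an apparent activation energy of 45.9 kJ mol⁻¹.
- At 14 mM my rate constants are 0.0281 min⁻¹ at −5 °C, 0.0835 min⁻¹ at 10 °C and 0.222 min⁻¹ at 25 °C.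
- Tuesday's looks nearly like the east run, and I expect it to end close by: it gets twice the catalyst-minutes, but at −5 °C my rate per unit of catalyst is 0.593 of the east run's. The burn of Tuesday's is therefore 0.112, more than the east run's, which gives 10.6% product.
- From the same rate constants I commit to 28.4% product for Sunday's and 58.9% for Saturday's, which is more than Sunday's.
- Thursday's spends 80 s hot, for a burn of 0.297, and the remaining time cold, for 0.0748, so the shorter stage burns more.
- 0.371 is then the burn of Thursday's, −ln of the fraction of starting material left at its end, and it gives 31.0% product. Saturday's is then my best flask.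
- The forecast, which reads the runs as “first order in starting material”, names Saturday's as best, with 30% for Thursday's, 10.5% for Tuesday's, 28% for Sunday's and 58% for Saturday's; my Thursday's and Saturday's figures are higher.
- The flasks give 29.9% for Thursday's, 10.3% for Tuesday's, 29.0% for Sunday's and 57.3% for Saturday's, so Saturday's is best. At the change of temperature, after 1.33 min, Thursday's still holds 75.7% starting material. My burn of 0.371 leaves 69.0% at the end of Thursday's, and the flask has 70% left.

    starting material + free catalyst → catalyst intermediate A (k = 0.290 L mol⁻¹ s⁻¹, Ea = 35.0 kJ mol⁻¹)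
    catalyst intermediate A ⇌ catalyst intermediate B (K = 0.830, k = 4.50 s⁻¹, Ea = 68.0 kJ mol⁻¹, ΔH = −63.0 kJ mol⁻¹)
    catalyst intermediate B → free catalyst + product (k = 160 s⁻¹, Ea = 65.0 kJ mol⁻¹)
    2 starting material → homo dimer (k = 5.90 × 10⁻⁶ L mol⁻¹ s⁻¹, Ea = 67.0 kJ mol⁻¹)
    (constants at 25 °C)

- A neighbouring flask is Thursday's with 0.035 M of free catalyst. Scaling my burn by 2.50 gives 0.928, so 60.5% product; the computed flask gives 61.0%.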